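**Plan**
- Feature: O1, C2 (with its 4-hydroxyphenyl ring), C3 and the ring A oxygenated at C4 form a 2-aryl-2,3-dihydrobenzofuran that is a 5,7-dioxygenated flavanone short of one ring atom. The flavanone carbonyl carbon becomes the ipso carbon of the aryl group on C3, and O7 becomes the handle for the styryl group at C6.
- Cuts, in order: the eight O–Me bonds; the styryl C6–vinyl bond (Heck); the outer dihydrofuran at C2'–C3' (carbene C–H insertion) and C3a'–C3' (aryllithium acylation); the central resorcinol ring back to the C3 carboxyl carbon plus acetylacetone; the inner C3–C3a bond (back to a flavanone); the flavanone C2–aryl bond (back to a chromone).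
- Forward order of rings: pyranone ring (chromone, then flavanone), contraction to the inner dihydrofuran, central benzene ring by triketone aldol, outer dihydrofuran by C–H insertion, then styryl group and demethylation.
- Stereochemistry: C2 from rhodium-catalysed asymmetric conjugate addition; C3 relayed from C2 in the ring contraction; C3' from a chiral dirhodium catalyst, because the inner unit is too remote to steer it; C2' relayed from C3' by acid equilibration to the trans ring.

Key step: step 5

Assumption: the sense of induction of the two chiral catalysts (steps 4 and 14) is taken by analogy with their simple substrates; if either proves opposite, the enantiomeric ligand or catalyst is used with no other change.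

Notation: DBF* = the (2R,3R)-6-(benzyloxy)-4-methoxy-2-(4-methoxyphenyl)-2,3-dihydro-1-benzofuran-3-yl group. Primed locants belong to the outer dihydrobenzofuran.

Step 1
Reactants: 1 2',4',6'-trihydroxyacetophenone; 2 benzyl bromide
Product: 3 1-[4-(benzyloxy)-2,6-dihydroxyphenyl]ethanone
Conditions: BnBr (1.0 equiv), K2CO3, DMF, rt
Reagents that add atoms: none
Why: Williamson ether synthesis under weak base, in which the 4-hydroxyl, the only one not chelated to the acetyl carbonyl and the most acidic, should be alkylated first by one equivalent of benzyl bromide.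

Step 2
Reactants: 3 1-[4-(benzyloxy)-2,6-dihydroxyphenyl]ethanone
Product: 4 1-[4-(benzyloxy)-2-hydroxy-6-methoxyphenyl]ethanone
Conditions: Me2SO4 (1.05 equiv), K2CO3, acetone, reflux
Reagents that add atoms: dimethyl sulfate, COS(=O)(=O)OC
Why: Williamson O-methylation in which, once one of the two equivalent chelated hydroxyls is methylated, the other is held in a strong hydrogen bond to the ketone and should react much more slowly, leaving the phenol that becomes the ring oxygen.

Step 3
Reactants: 4 1-[4-(benzyloxy)-2-hydroxy-6-methoxyphenyl]ethanone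
Product: 6 7-(benzyloxy)-5-methoxy-4H-chromen-4-one, via enaminone 5 (not isolated)
Conditions: Me2NCH(OMe)2, toluene, 100 °C; then conc. HCl, CH2Cl2, 40 °C
Reagents that add atoms: N,N-dimethylformamide dimethyl acetal, COC(OC)N(C)C
Why: Enaminone route to chromones, in which condensation of the methyl ketone with the formamide acetal gives the β-dimethylamino enone and acid then drives conjugate addition of the phenol and loss of dimethylamine (addition–elimination, 6-endo-trig) to close the pyranone ring.

Step 4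
Reactants: 6 7-(benzyloxy)-5-methoxy-4H-chromen-4-one; 7 4-methoxyphenylboronic acid
Product: 8 (2R)-7-(benzyloxy)-5-methoxy-2-(4-methoxyphenyl)chroman-4-one
Conditions: [Rh(OH)(cod)]2 (cat.), (R)-MeO-F12-BIPHEP [(R)-6,6'-dimethoxy-2,2'-bis{bis(3,4,5-trifluorophenyl)phosphino}biphenyl], toluene/H2O, 40 °C
Reagents that add atoms: none
Why: Rhodium-catalysed asymmetric conjugate addition of an arylboronic acid to an enone (Hayashi–Miyaura reaction), known for chromones, in which the aryl–rhodium species bearing the C2-symmetric bisphosphine adds to one face of C2 and water protonates the rhodium enolate, the electron-poor ligand giving turnover fast enough that the flavanone is not opened to the chalcone; the (R)-ligand is expected to give 2R by analogy with its sense for cyclic enones.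

Step 5
Reactants: 8 (2R)-7-(benzyloxy)-5-methoxy-2-(4-methoxyphenyl)chroman-4-one
Product: 10 methyl (2R,3R)-6-(benzyloxy)-4-methoxy-2-(4-methoxyphenyl)-2,3-dihydro-1-benzofuran-3-carboxylate, via methyl enol ether 9 (not isolated)
Conditions: PhI(OAc)2 (1.2 equiv), conc. H2SO4 (cat.), HC(OMe)3, rt; aqueous work-up
Reagents that add atoms: trimethyl orthoformate, COC(OC)OC; water, O
Why: This is an oxidative 1,2-aryl shift with ring contraction, a known reaction of flavanones and the hypervalent-iodine counterpart of the Tl(NO3)3 rearrangement of aryl ketones to methyl arylacetates: acid and orthoformate turn the ketone into enol ether 9, which the trivalent iodine reagent attacks at C3 on the face anti to the C2 aryl group, giving after methanol capture a C4 ketal with an equatorial C3–I bond. The ring A carbon C4a, antiperiplanar to that bond, then shifts from C4 to C3 with loss of iodobenzene, and the dimethoxycarbenium ion left at the old C4 ends as the methyl ester on work-up. The dihydrofuran ring is therefore closed by contraction of the pyranone, a phenonium-type shift that is formally a 3-exo-tet attack of C4a on C3, and the new C3–C3a bond forms with inversion at C3. C3 is controlled by C2, since anti iodination followed by inversion places the ester trans to the aryl group, which is also the thermodynamic arrangement, while C2 itself is not touched. The step needs ring A to migrate in preference to the C2 anisyl group (isoflavone) and to elimination (flavone); this should be secured by the 5,7-dioxygenated, phloroglucinol-type ring A and by ketalisation in orthoformate, which makes the dialkoxycarbenium ion the sink for the shift.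

Step 6
Reactants: 10 methyl (2R,3R)-6-(benzyloxy)-4-methoxy-2-(4-methoxyphenyl)-2,3-dihydro-1-benzofuran-3-carboxylate
Product: 11 DBF*-C(=O)N(OMe)Me [(2R,3R)-6-(benzyloxy)-N,4-dimethoxy-2-(4-methoxyphenyl)-N-methyl-2,3-dihydro-1-benzofuran-3-carboxamide]
Conditions: MeNH(OMe)·HCl, i-PrMgCl, THF, −20 to 0 °C
Reagents that add atoms: N,O-dimethylhydroxylamine hydrochloride, CNOC.Cl
Why: Aminolysis of the ester by the chloromagnesium amide of N,O-dimethylhydroxylamine (Weinreb amide synthesis), chosen because the adduct of this amide with a carbon nucleophile stays tetrahedral until work-up; should C3 be deprotonated, reprotonation returns the trans isomer, and loss of the ring oxygen from that enolate would be a stereoelectronically poor 5-endo process.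

Step 7
Reactants: 11 DBF*-C(=O)N(OMe)Me; 12 pentane-2,4-dione (acetylacetone)
Product: 14 1-DBF*-hexane-1,3,5-trione, via dilithio acetylacetonate 13 (not isolated)
Conditions: 12 (3 equiv), LiN(i-Pr)2 (6 equiv, commercial solution), THF, 0 °C; then 11, −78 to 0 °C; cold aqueous HCl quench
Reagents that add atoms: none
Why: Claisen-type C-acylation of the terminal carbanion of the acetylacetone dianion by the N-methoxy-N-methylamide (polyketide chain extension), in which the chelated tetrahedral adduct prevents a second addition and shields the C3–H from base, so that the 1,3,5-triketone is released only on acidic quench.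

Step 8
Reactants: 14 1-DBF*-hexane-1,3,5-trione
Product: 15 5-DBF*-benzene-1,3-diol
Conditions: KOH (1 M aq), MeOH, 0 °C to rt; then 2 M HCl
Reagents that add atoms: none
Why: Biomimetic intramolecular aldol condensation of a 1,3,5-triketone to a resorcinol, in which the enolate of the terminal methyl ketone adds to the C1 carbonyl (6-enolendo-exo-trig) and loss of one water plus enolisation of the two remaining carbonyls gives the aromatic ring irreversibly, whereas an aldol through C3 would create a quaternary centre that cannot aromatise and reverts; any epimerisation at C3 returns to trans.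

Step 9
Reactants: 15 5-DBF*-benzene-1,3-diol
Product: 16 (2R,3R)-6-(benzyloxy)-3-[3,5-bis(methoxymethoxy)phenyl]-4-methoxy-2-(4-methoxyphenyl)-2,3-dihydro-1-benzofuran
Conditions: MOMCl, i-Pr2NEt, CH2Cl2, 0 °C to rt
Reagents that add atoms: chloromethyl methyl ether, COCCl
Why: Double O-alkylation of the phenols to the bis(methoxymethyl) ether, whose two chelating acetal groups make the carbon between them the most readily lithiated site of the molecule and which is later removed by mild acid.

Step 10
Reactants: 16 (2R,3R)-6-(benzyloxy)-3-[3,5-bis(methoxymethoxy)phenyl]-4-methoxy-2-(4-methoxyphenyl)-2,3-dihydro-1-benzofuran; 17 3,5-dimethoxybenzoyl chloride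
Product: 20 (4-DBF*-2,6-dihydroxyphenyl)(3,5-dimethoxyphenyl)methanone, via aryllithium 18 (not isolated), via bis-MOM ketone 19 (not isolated)
Conditions: n-BuLi (1.1 equiv), THF, −20 to 0 °C; 17, −78 °C to rt; then 2 M HCl, MeOH, rt
Reagents that add atoms: none
Why: Directed ortho-metalation, acylation and acetal cleavage in one flask: the carbon flanked by two MOM ethers should be lithiated much faster than the ring A positions flanked by methyl, benzyl or aryl ethers, the aryllithium adds only once because the di-ortho-substituted ketone is too hindered for a second addition, and dilute HCl in methanol removes the MOM groups now chelated to the ketone.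

Step 11
Reactants: 20 (4-DBF*-2,6-dihydroxyphenyl)(3,5-dimethoxyphenyl)methanone
Product: 21 (4-DBF*-2-hydroxy-6-methoxyphenyl)(3,5-dimethoxyphenyl)methanone
Conditions: Me2SO4 (1.05 equiv), K2CO3, acetone, reflux
Reagents that add atoms: dimethyl sulfate, COS(=O)(=O)OC
Why: Williamson mono-methylation with the same selectivity as in step 2, since after the first methylation the second hydroxyl is locked in a hydrogen bond to the benzophenone carbonyl.

Step 12
Reactants: 21 (4-DBF*-2-hydroxy-6-methoxyphenyl)(3,5-dimethoxyphenyl)methanone; 22 2,4-dimethoxybenzyl alcohol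
Product: 23 {4-DBF*-2-[(2,4-dimethoxybenzyl)oxy]-6-methoxyphenyl}(3,5-dimethoxyphenyl)methanone
Conditions: PPh3, DIAD, THF, 0 °C to rt
Reagents that add atoms: none
Why: Mitsunobu etherification of the remaining acidic, chelated phenol with the primary benzylic alcohol, which installs the 2,4-dimethoxybenzyl ether under neutral conditions and avoids the unstable benzyl chloride.

Step 13
Reactants: 23 {4-DBF*-2-[(2,4-dimethoxybenzyl)oxy]-6-methoxyphenyl}(3,5-dimethoxyphenyl)methanone
Product: 24 hydrazone of 23 (E/Z mixture)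
Conditions: N2H4·H2O (excess), AcOH (cat.), n-BuOH, 110 °C
Reagents that add atoms: hydrazine, NN
Why: Hydrazone formation by acid-catalysed condensation, forced by a large excess of hydrazine and heat because the ketone is hindered by two ortho alkoxy groups; all ethers present are inert to these conditions.

Step 14
Reactants: 24 hydrazone of 23
Product: 27 (2R,3R)-6-(benzyloxy)-3-[(2R,3R)-2-(2,4-dimethoxyphenyl)-3-(3,5-dimethoxyphenyl)-4-methoxy-2,3-dihydro-1-benzofuran-6-yl]-4-methoxy-2-(4-methoxyphenyl)-2,3-dihydro-1-benzofuran, via diazo compound 25 (not isolated), via cis isomer 26 (not isolated)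
Conditions: MnO2, CH2Cl2, 0 °C to rt, filter; Rh2(R-PTAD)4 (1 mol %), CH2Cl2, 0 °C; then CF3CO2H, 0 °C to rt
Reagents that add atoms: none
Why: Dehydrogenation of the hydrazone to the diaryldiazomethane and intramolecular 1,5 C–H insertion of the derived donor/donor rhodium carbene into the benzylic ether C–H bond, a known enantioselective route to 2,3-diaryl-2,3-dihydrobenzofurans, in which the chiral dirhodium tetracarboxylate fixes C3' (3'R expected, with C2' cis) and the doubly activated benzylic C–H bond is preferred over the methoxy C–H bonds; CF3CO2H then reversibly ionises the C2'–O bond to the 2,4-dimethoxybenzylic cation, which recloses to the more stable trans ring, so that C2' is relayed from C3'.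

Step 15
Reactants: 27 (the 6-benzyloxy bis-dihydrobenzofuran from step 14)
Product: 28 (2R,3R)-3-[(2R,3R)-2-(2,4-dimethoxyphenyl)-3-(3,5-dimethoxyphenyl)-4-methoxy-2,3-dihydro-1-benzofuran-6-yl]-4-methoxy-2-(4-methoxyphenyl)-2,3-dihydro-1-benzofuran-6-ol
Conditions: H2 (1 atm), Pd/C (10% palladium on carbon), EtOAc, rt
Reagents that add atoms: none
Why: Catalytic hydrogenolysis of the primary aryl benzyl ether; under neutral conditions at one atmosphere the secondary, hindered ring C2–O bonds of the two dihydrofurans should be cleaved far more slowly.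

Step 16
Reactants: 28 (the 6-ol from step 15)
Product: 29 (2R,3R)-3-[(2R,3R)-2-(2,4-dimethoxyphenyl)-3-(3,5-dimethoxyphenyl)-4-methoxy-2,3-dihydro-1-benzofuran-6-yl]-4-methoxy-2-(4-methoxyphenyl)-2,3-dihydro-1-benzofuran-6-yl trifluoromethanesulfonate
Conditions: PhNTf2, Et3N, DMAP (cat.), CH2Cl2, rt
Reagents that add atoms: N-phenylbis(trifluoromethanesulfonimide), O=S(=O)(N(c1ccccc1)S(=O)(=O)C(F)(F)F)C(F)(F)F
Why: O-Sulfonylation of the only free phenol with N-phenyltriflimide gives the aryl triflate needed for cross-coupling, no other nucleophilic site being present.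

Step 17
Reactants: 29 (the 6-triflate from step 16); 30 4-methoxystyrene
Product: 31 (2R,3R)-3-[(2R,3R)-2-(2,4-dimethoxyphenyl)-3-(3,5-dimethoxyphenyl)-4-methoxy-2,3-dihydro-1-benzofuran-6-yl]-4-methoxy-2-(4-methoxyphenyl)-6-[(E)-2-(4-methoxyphenyl)ethenyl]-2,3-dihydro-1-benzofuran
Conditions: PdCl2(PPh3)2 (cat.), LiCl, Et3N, DMF, 100 °C
Reagents that add atoms: none
Why: Mizoroki–Heck reaction, in which zerovalent palladium inserts into the aryl–OTf bond, chloride gives the neutral arylpalladium chloride that adds to the unsubstituted terminus of the styrene, and syn β-hydride elimination gives the E-stilbene; no stereocentre carries an acidic hydrogen under these conditions.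

Step 18
Reactants: 31 (the octamethyl ether from step 17)
Product: 32 CNP0118407.2, (2R,3R)-3-[(2R,3R)-2-(2,4-dihydroxyphenyl)-3-(3,5-dihydroxyphenyl)-4-hydroxy-2,3-dihydro-1-benzofuran-6-yl]-2-(4-hydroxyphenyl)-6-[(E)-2-(4-hydroxyphenyl)ethenyl]-2,3-dihydro-1-benzofuran-4-ol
Conditions: BBr3 (excess), CH2Cl2, −78 °C to rt; then H2O
Reagents that add atoms: none
Why: Lewis acid cleavage of all eight aryl methyl ethers by BBr3, the usual last step for permethylated stilbene oligomers; both dihydrofurans are already trans, the thermodynamic arrangement, so reversible C2–O ionisation cannot change them, and C3 and C3' are not touched.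

**Compound list**
1 | 2',4',6'-trihydroxyacetophenone | CC(=O)c1c(O)cc(O)cc1O | starting material
2 | benzyl bromide | BrCc1ccccc1 | starting material
3 | 1-[4-(benzyloxy)-2,6-dihydroxyphenyl]ethanone | CC(=O)c1c(O)cc(OCc2ccccc2)cc1O | intermediate
4 | 1-[4-(benzyloxy)-2-hydroxy-6-methoxyphenyl]ethanone | CC(=O)c1c(O)cc(OCc2ccccc2)cc1OC | intermediate
5 | (E)-1-[4-(benzyloxy)-2-hydroxy-6-methoxyphenyl]-3-(dimethylamino)prop-2-en-1-one | CN(C)/C=C/C(=O)c1c(O)cc(OCc2ccccc2)cc1OC | intermediate
6 | 7-(benzyloxy)-5-methoxy-4H-chromen-4-one | COc1cc(OCc2ccccc2)cc2occc(=O)c12 | intermediate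
7 | 4-methoxyphenylboronic acid | COc1ccc(B(O)O)cc1 | starting material
8 | (2R)-7-(benzyloxy)-5-methoxy-2-(4-methoxyphenyl)chroman-4-one | COc1cc(OCc2ccccc2)cc2O[C@@H](c3ccc(OC)cc3)CC(=O)c12 | intermediate
9 | (2R)-7-(benzyloxy)-4,5-dimethoxy-2-(4-methoxyphenyl)-2H-chromene | COC1=C[C@H](c2ccc(OC)cc2)Oc2cc(OCc3ccccc3)cc(OC)c12 | intermediate
10 | methyl (2R,3R)-6-(benzyloxy)-4-methoxy-2-(4-methoxyphenyl)-2,3-dihydro-1-benzofuran-3-carboxylate | COc1cc(OCc2ccccc2)cc2O[C@@H](c3ccc(OC)cc3)[C@H](C(=O)OC)c12 | intermediate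
11 | (2R,3R)-6-(benzyloxy)-N,4-dimethoxy-2-(4-methoxyphenyl)-N-methyl-2,3-dihydro-1-benzofuran-3-carboxamide | COc1cc(OCc2ccccc2)cc2O[C@@H](c3ccc(OC)cc3)[C@H](C(=O)N(C)OC)c12 | intermediate
12 | pentane-2,4-dione | CC(=O)CC(C)=O | starting material
13 | dilithium pentane-2,4-dione-1,3-diide (dilithio acetylacetonate) | [Li+].[Li+].C=C([O-])C=C(C)[O-] | intermediate
14 | 1-DBF*-hexane-1,3,5-trione | COc1cc(OCc2ccccc2)cc2O[C@@H](c3ccc(OC)cc3)[C@H](C(=O)CC(=O)CC(C)=O)c12 | intermediate
15 | 5-DBF*-benzene-1,3-diol | COc1cc(OCc2ccccc2)cc2O[C@@H](c3ccc(OC)cc3)[C@H](c3cc(O)cc(O)c3)c12 | intermediate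
16 | (2R,3R)-6-(benzyloxy)-3-[3,5-bis(methoxymethoxy)phenyl]-4-methoxy-2-(4-methoxyphenyl)-2,3-dihydro-1-benzofuran | COc1cc(OCc2ccccc2)cc2O[C@@H](c3ccc(OC)cc3)[C@H](c3cc(OCOC)cc(OCOC)c3)c12 | intermediate
17 | 3,5-dimethoxybenzoyl chloride | COc1cc(OC)cc(c1)C(Cl)=O | starting material
18 | [4-DBF*-2,6-bis(methoxymethoxy)phenyl]lithium | COc1cc(OCc2ccccc2)cc2O[C@@H](c3ccc(OC)cc3)[C@H](c3cc(OCOC)c([Li])c(OCOC)c3)c12 | intermediate
19 | [4-DBF*-2,6-bis(methoxymethoxy)phenyl](3,5-dimethoxyphenyl)methanone | COc1cc(OCc2ccccc2)cc2O[C@@H](c3ccc(OC)cc3)[C@H](c3cc(OCOC)c(C(=O)c4cc(OC)cc(OC)c4)c(OCOC)c3)c12 | intermediate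
20 | (4-DBF*-2,6-dihydroxyphenyl)(3,5-dimethoxyphenyl)methanone | COc1cc(OCc2ccccc2)cc2O[C@@H](c3ccc(OC)cc3)[C@H](c3cc(O)c(C(=O)c4cc(OC)cc(OC)c4)c(O)c3)c12 | intermediate
21 | (4-DBF*-2-hydroxy-6-methoxyphenyl)(3,5-dimethoxyphenyl)methanone | COc1cc(OCc2ccccc2)cc2O[C@@H](c3ccc(OC)cc3)[C@H](c3cc(O)c(C(=O)c4cc(OC)cc(OC)c4)c(OC)c3)c12 | intermediate
22 | 2,4-dimethoxybenzyl alcohol | COc1ccc(CO)c(OC)c1 | starting material
23 | {4-DBF*-2-[(2,4-dimethoxybenzyl)oxy]-6-methoxyphenyl}(3,5-dimethoxyphenyl)methanone | COc1cc(OCc2ccccc2)cc2O[C@@H](c3ccc(OC)cc3)[C@H](c3cc(OCc4ccc(OC)cc4OC)c(C(=O)c4cc(OC)cc(OC)c4)c(OC)c3)c12 | intermediate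
24 | hydrazone of 23 (E/Z mixture at C=N) | COc1cc(OCc2ccccc2)cc2O[C@@H](c3ccc(OC)cc3)[C@H](c3cc(OCc4ccc(OC)cc4OC)c(C(=NN)c4cc(OC)cc(OC)c4)c(OC)c3)c12 | intermediate
25 | (2R,3R)-6-(benzyloxy)-3-{4-[diazo(3,5-dimethoxyphenyl)methyl]-3-[(2,4-dimethoxybenzyl)oxy]-5-methoxyphenyl}-4-methoxy-2-(4-methoxyphenyl)-2,3-dihydro-1-benzofuran | COc1cc(OCc2ccccc2)cc2O[C@@H](c3ccc(OC)cc3)[C@H](c3cc(OCc4ccc(OC)cc4OC)c(C(=[N+]=[N-])c4cc(OC)cc(OC)c4)c(OC)c3)c12 | intermediate
26 | (2R,3R)-6-(benzyloxy)-3-[(2S,3R)-2-(2,4-dimethoxyphenyl)-3-(3,5-dimethoxyphenyl)-4-methoxy-2,3-dihydro-1-benzofuran-6-yl]-4-methoxy-2-(4-methoxyphenyl)-2,3-dihydro-1-benzofuran (outer ring cis) | COc1cc(OCc2ccccc2)cc2O[C@@H](c3ccc(OC)cc3)[C@H](c3cc(OC)c4c(c3)O[C@H](c3ccc(OC)cc3OC)[C@@H]4c3cc(OC)cc(OC)c3)c12 | intermediate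
27 | (2R,3R)-6-(benzyloxy)-3-[(2R,3R)-2-(2,4-dimethoxyphenyl)-3-(3,5-dimethoxyphenyl)-4-methoxy-2,3-dihydro-1-benzofuran-6-yl]-4-methoxy-2-(4-methoxyphenyl)-2,3-dihydro-1-benzofuran | COc1cc(OCc2ccccc2)cc2O[C@@H](c3ccc(OC)cc3)[C@H](c3cc(OC)c4c(c3)O[C@@H](c3ccc(OC)cc3OC)[C@@H]4c3cc(OC)cc(OC)c3)c12 | intermediate
28 | (2R,3R)-3-[(2R,3R)-2-(2,4-dimethoxyphenyl)-3-(3,5-dimethoxyphenyl)-4-methoxy-2,3-dihydro-1-benzofuran-6-yl]-4-methoxy-2-(4-methoxyphenyl)-2,3-dihydro-1-benzofuran-6-ol | COc1cc(O)cc2O[C@@H](c3ccc(OC)cc3)[C@H](c3cc(OC)c4c(c3)O[C@@H](c3ccc(OC)cc3OC)[C@@H]4c3cc(OC)cc(OC)c3)c12 | intermediate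
29 | 6-trifluoromethanesulfonate of 28 | COc1cc(OS(=O)(=O)C(F)(F)F)cc2O[C@@H](c3ccc(OC)cc3)[C@H](c3cc(OC)c4c(c3)O[C@@H](c3ccc(OC)cc3OC)[C@@H]4c3cc(OC)cc(OC)c3)c12 | intermediate
30 | 4-methoxystyrene | C=Cc1ccc(OC)cc1 | starting material
31 | (2R,3R)-3-[(2R,3R)-2-(2,4-dimethoxyphenyl)-3-(3,5-dimethoxyphenyl)-4-methoxy-2,3-dihydro-1-benzofuran-6-yl]-4-methoxy-2-(4-methoxyphenyl)-6-[(E)-2-(4-methoxyphenyl)ethenyl]-2,3-dihydro-1-benzofuran | COc1ccc(/C=C/c2cc(OC)c3c(c2)O[C@@H](c2ccc(OC)cc2)[C@@H]3c2cc(OC)c3c(c2)O[C@@H](c2ccc(OC)cc2OC)[C@@H]3c2cc(OC)cc(OC)c2)cc1 | intermediate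
32 | CNP0118407.2, (2R,3R)-3-[(2R,3R)-2-(2,4-dihydroxyphenyl)-3-(3,5-dihydroxyphenyl)-4-hydroxy-2,3-dihydro-1-benzofuran-6-yl]-2-(4-hydroxyphenyl)-6-[(E)-2-(4-hydroxyphenyl)ethenyl]-2,3-dihydro-1-benzofuran-4-ol | Oc1ccc(/C=C/c2cc(O)c3c(c2)O[C@@H](c2ccc(O)cc2)[C@@H]3c2cc(O)c3c(c2)O[C@@H](c2ccc(O)cc2O)[C@@H]3c2cc(O)cc(O)c2)cc1 | target

**Step count and risks**

Total steps: 18. Longest linear sequence: 18 steps (from 1 to 32; all other starting materials enter this one line).

Steps most likely to fail:

Step 8. Ring closure by the unactivated methyl terminus onto the hindered C1 ketone may be slow, which would leave time for hydroxide cleavage of the polyketone chain (retro-Claisen) and for enolisation at C3. The fallback sets out from 11 and returns at 15. Compound 11 is acylated at −78 °C onto the dianion (LiN(i-Pr)2, THF) of 2,2-dimethyl-6-(2-oxopropyl)-4H-1,3-dioxin-4-one F1, which is made in one step from commercial 2,2,6-trimethyl-4H-1,3-dioxin-4-one with LiN(SiMe3)2 and acetyl chloride; this gives the diketo-dioxinone F2. In F2 the ring-closing carbon is the dioxinone C5, a vinylogous β-keto ester position, so triethylamine in CH2Cl2 should suffice for the aldol and CF3CO2H completes the dehydration to the acetonide-protected resorcylate F3. KOH in aqueous methanol at about 100 °C, followed by acidification, opens the acetonide and decarboxylates the salicylic acid to 15.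

Step 14. Insertion by a carbene flanked by two ortho alkoxy groups may be sluggish, so that azine formation or insertion into the neighbouring methoxy group competes, or facial control by the catalyst may be insufficient. The fallback sets out from 16 and returns at 27. Compound 16 is lithiated as in step 10 and quenched with 3,5-dimethoxybenzaldehyde to give the diaryl carbinol F4 (both carbinol epimers, immaterial). Sodium p-toluenesulfinate and HCl in methanol remove the MOM groups and replace the benzylic hydroxyl, giving the sulfone F5, a stable ortho-quinone methide precursor. Cs2CO3 in CH2Cl2 then releases the quinone methide and the ylide of (2,4-dimethoxybenzyl)dimethylsulfonium tetrafluoroborate F6 (from 22, Me2S and HBF4); conjugate addition and 5-exo-tet closure should give the trans 2,3-diaryl-dihydrobenzofuran-4-ol. The planar quinone methide is not steered by the inner unit, so both trans diastereomers are expected: the wanted (2R,3R) phenol F7 and its (2S,3S) isomer F8. They are diastereomers and are to be separated by chromatography; a sulfonium salt of a chiral sulfide would be tried for reagent control. Methylation of F7 (MeI, K2CO3, DMF) gives 27.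

Step 5. The C2 anisyl group may migrate instead of ring A (isoflavone), the flavanone may be dehydrogenated to the flavone, or the iodine reagent may attack the very electron-rich ring A. The fallback sets out from 8 and returns at 10, and makes the same C3–C3a bond by a Wolff ring contraction. Compound 8 is enolised with LiN(SiMe3)2 in THF at −78 °C, where the enolate should not open to the chalcone, and acylated with CF3CO2CH2CF3 to the 3-trifluoroacetyl flavanone F9 (not isolated). Detrifluoroacetylative diazo transfer with MsN3 and Et3N in MeCN gives the 3-diazo flavanone F10. Irradiation at about 350 nm in methanol should expel nitrogen, shift the ring A carbon from the carbonyl carbon to C3 and trap the ketene as ester 10 together with its cis isomer F11, which NaOMe in methanol equilibrates to 10.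

**Further compounds**
F1 | step 8 | 2,2-dimethyl-6-(2-oxopropyl)-4H-1,3-dioxin-4-one | CC(=O)CC1=CC(=O)OC(C)(C)O1
F2 | step 8 | 6-(4-DBF*-2,4-dioxobutyl)-2,2-dimethyl-4H-1,3-dioxin-4-one | COc1cc(OCc2ccccc2)cc2O[C@@H](c3ccc(OC)cc3)[C@H](C(=O)CC(=O)CC3=CC(=O)OC(C)(C)O3)c12
F3 | step 8 | 5-DBF*-7-hydroxy-2,2-dimethyl-4H-1,3-benzodioxin-4-one | COc1cc(OCc2ccccc2)cc2O[C@@H](c3ccc(OC)cc3)[C@H](c3cc(O)cc4OC(C)(C)OC(=O)c34)c12
F4 | step 14 | [4-DBF*-2,6-bis(methoxymethoxy)phenyl](3,5-dimethoxyphenyl)methanol (carbinol epimers) | COc1cc(OCc2ccccc2)cc2O[C@@H](c3ccc(OC)cc3)[C@H](c3cc(OCOC)c(C(O)c4cc(OC)cc(OC)c4)c(OCOC)c3)c12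
F5 | step 14 | 5-DBF*-2-[(3,5-dimethoxyphenyl)(4-methylbenzenesulfonyl)methyl]benzene-1,3-diol (epimers at the sulfonyl carbon) | COc1cc(OCc2ccccc2)cc2O[C@@H](c3ccc(OC)cc3)[C@H](c3cc(O)c(C(c4cc(OC)cc(OC)c4)S(=O)(=O)c4ccc(C)cc4)c(O)c3)c12
F6 | step 14 | (2,4-dimethoxybenzyl)dimethylsulfonium tetrafluoroborate | COc1ccc(C[S+](C)C)c(OC)c1.F[B-](F)(F)F
F7 | step 14 | (2R,3R)-6-DBF*-2-(2,4-dimethoxyphenyl)-3-(3,5-dimethoxyphenyl)-2,3-dihydro-1-benzofuran-4-ol | COc1cc(OCc2ccccc2)cc2O[C@@H](c3ccc(OC)cc3)[C@H](c3cc(O)c4c(c3)O[C@@H](c3ccc(OC)cc3OC)[C@@H]4c3cc(OC)cc(OC)c3)c12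
F8 | step 14 | (2S,3S)-6-DBF*-2-(2,4-dimethoxyphenyl)-3-(3,5-dimethoxyphenyl)-2,3-dihydro-1-benzofuran-4-ol | COc1cc(OCc2ccccc2)cc2O[C@@H](c3ccc(OC)cc3)[C@H](c3cc(O)c4c(c3)O[C@H](c3ccc(OC)cc3OC)[C@H]4c3cc(OC)cc(OC)c3)c12
F9 | step 5 | (2R)-7-(benzyloxy)-5-methoxy-2-(4-methoxyphenyl)-3-(trifluoroacetyl)chroman-4-one (C3 epimers and enol) | COc1cc(OCc2ccccc2)cc2O[C@@H](c3ccc(OC)cc3)C(C(=O)C(F)(F)F)C(=O)c12
F10 | step 5 | (2S)-7-(benzyloxy)-3-diazo-5-methoxy-2-(4-methoxyphenyl)chroman-4-one | COc1cc(OCc2ccccc2)cc2O[C@@H](c3ccc(OC)cc3)C(=[N+]=[N-])C(=O)c12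
F11 | step 5 | methyl (2R,3S)-6-(benzyloxy)-4-methoxy-2-(4-methoxyphenyl)-2,3-dihydro-1-benzofuran-3-carboxylate (cis) | COc1cc(OCc2ccccc2)cc2O[C@@H](c3ccc(OC)cc3)[C@@H](C(=O)OC)c12
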